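A leftover first: at 25.0 min the spring flask still holds 39.0% of its free monomer, yet over the last 5.00 min its monomer in chains rose by 0.9 percentage points. So what stalls there?

| flask | free monomer | transfer agent | initiator | temperature | remark | time |
|---|---|---|---|---|---|---|
| spring | 0.80 M | 8 mM | 0.38 mol% | 70 °C | run made earlier |  |
| dawn | 0.80 M | 8 mM | 0.56 mol% | 88 °C | run made earlier |  |
| autumn | 1.2 M | 8 mM | 0.75 mol% | 70 °C | run made earlier |  |
| beta | 0.80 M | 8.00 mM | 0.75 mol% | 100 °C |  | 10 min |
| epsilon | 0.80 M | 8.00 mM | 0.75 mol% | 75 °C |  | 10 min |

| run | time / min | monomer in chains / % | free monomer / % |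
|---|---|---|---|
| spring | 2.00 | 9.1 | 86.5 |
| spring | 4.00 | 17.1 | 74.5 |
| spring | 6.00 | 20.9 | 66.8 |
| spring | 8.00 | 23.7 | 61.1 |
| spring | 20.0 | 25.7 | 43.5 |
| spring | 25.0 | 26.6 | 39.0 |
| dawn | 0.833 | 20.7 | 66.2 |
| dawn | 2.50 | 39.8 | 33.0 |
| dawn | 4.00 | 43.3 | 21.2 |
| dawn | 5.00 | 44.6 | 16.6 |
| dawn | 10.0 | 45.6 | 6.2 |
| autumn | 2.00 | 28.0 | 67.8 |
| autumn | 4.00 | 47.7 | 45.4 |
| autumn | 6.00 | 57.5 | 32.8 |
| autumn | 12.0 | 71.3 | 16.5 |
| autumn | 25.0 | 79.4 | 5.7 |

(standard deviation of a reading: 0.3 percentage points)

- what may be going on: free monomer -> uncatalysed product; living end + transfer agent -> dead chain; free monomer + living end -> monomer in chains + living end; free monomer + initiator -> living end + monomer in chains; initiator + monomer in chains -> spent initiator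

* the flask that comes out highest in amount of monomer in chains, in percent of the free monomer charged, or "all alike" when all lie within 1.5 percentage points (beta / epsilon / all alike)
* monomer in chains at the end, in percent of the free monomer charged, beta
* monomer in chains at the end, in percent of the free monomer charged, epsilon

What does one initiator do? Follow it. It meets free monomer and becomes a living end. The end adds free monomer, link after link, until it meets transfer agent and becomes a dead chain. In the spring flask, transfer agent at 8 mM stands above the 3.04 mM of initiator.

Then what do you count? Monomers in chains per initiator charged. The spring run's last reading gives 70.0, and the dawn run's gives 81.4.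

But the autumn run gives 106, so your number moves. Yes, but the autumn flask is a different case in two settings: it starts from 1.2 M of free monomer, and its 9.00 mM of initiator exceeds its 8 mM of transfer agent. Beta and epsilon each hold 6.00 mM, below 8.00 mM, as in the spring and dawn runs. So I take the mean of those two as the chain yield, a kinetic chain length counted per initiator charged: 75.7.

And heat? By its last reading the dawn flask had 48.2% of its charge neither free nor in chains, which I read as uncatalysed product, yet its chain yield stands above the spring one.

Your answer? With equal loadings, I reckon 56.8% for each flask. The two readings span 52.5% to 61.1%, so I name no winner. The forecast differs: epsilon, with 47% for beta and 54% for epsilon, on the ground that “heat favours the side reaction”.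

The flasks give 53.6% in beta and 52.8% in epsilon, 0.80 points apart, so the verdict is all alike. At 10.0 min, beta holds 0.00583 M of dead chain against 6.00 mM of initiator charged. The chain yields come to 71.5 and 70.5, against my 75.7.

    free monomer → uncatalysed product (k = 0.0110 s⁻¹, Ea = 117 kJ mol⁻¹)
    living end + transfer agent → dead chain (kL = 3.00 M⁻¹ s⁻¹, Ea = 41.0 kJ mol⁻¹)
    free monomer + living end → monomer in chains + living end, rate k3*[living end]*[free monomer] (k = 4.80 M⁻¹ s⁻¹, Ea = 70.0 kJ mol⁻¹)
    free monomer + initiator → living end + monomer in chains (k = 0.160 M⁻¹ s⁻¹, Ea = 78.0 kJ mol⁻¹)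
    initiator + monomer in chains → spent initiator (k = 0.0170 M⁻¹ s⁻¹, Ea = 86.0 kJ mol⁻¹)
    (constants at 100 °C)

A neighbour of epsilon charged with 1.3 mol% of initiator has 10.4 mM of it, above 8.00 mM, which lies outside the case I took the chain yield from, so 75.7 is stretched when it gives 98.4%. Computed, that neighbour reaches 77.8% at 10.0 min, a chain yield of 59.8, with 7.7% of its free monomer left.

The runs were computed for substances that don't exist, noise included.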